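Ring C is opened at both bonds of C3. The feature exploited is this: of C2, C3 and C4, only methoxy-bearing C3 is below the acid oxidation level. C4 is the carboxyl carbon of a ring A salicylic acid (C4a–C4, C8a–O1), and C2 is the carbonyl carbon of the ring B benzoate on O1. A methoxymethylene phosphorane can therefore staple the two acyl carbons together. In one operation it is acylated at C4 and then olefinates C2, which makes C3–C4 and C2=C3 and closes the pyranone. The precursor is 2-hydroxy-3,4,6-trimethoxybenzoyl chloride bearing the 2,3,4-trimethoxybenzoyl group on its phenol oxygen. The para C5/C8 methyl ethers leave last via the 5,8-quinone.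

Key step: step 5

Assumption: the target has no stereocentre and no configurationally stable axis (rotation about C2–C1' is free), so it is achiral, no enantiomer has to be chosen and no SMILES needs a stereodescriptor; flavone numbering is used for the later compounds.

Step 1
Reactants: 1 1,2,3,5-tetramethoxybenzene
Product: 3 2,3,4,6-tetramethoxybenzoic acid, via aryllithium 2 (not isolated)
Conditions: n-BuLi (1.1 equiv), THF, 0 °C → rt; CO2 (g), −78 °C → rt; cold 1 M HCl
Reagents that add atoms: carbon dioxide, O=C=O
Why: Directed ortho-metalation followed by carboxylation: the two ring hydrogens of 1 are equivalent and each sits between two methoxy groups, so only aryllithium 2 can form, and CO2 places the future C4 on the future C4a.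

Step 2
Reactants: 3 2,3,4,6-tetramethoxybenzoic acid
Product: 4 2-hydroxy-3,4,6-trimethoxybenzoic acid
Conditions: BCl3 (1.1 equiv), CH2Cl2, −78 → 0 °C; H2O
Reagents that add atoms: none
Why: Chelation-assisted aryl methyl ether cleavage: boron binds the carboxyl oxygen and one ortho methoxy oxygen in a six-membered chelate and chloride takes the methyl group, and of the two ortho ethers of 3 the 2-OMe, wedged between the carboxyl group and the 3-OMe, is twisted out of conjugation and is therefore the more basic and more strained one, the same site preference that Lewis acid acylations of 1 show when they end in 2-hydroxy-3,4,6-trimethoxyphenyl ketones; the single equivalent of boron stays locked in the salicylate chelate, which stops a second cleavage.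

Step 3
Reactants: 4 2-hydroxy-3,4,6-trimethoxybenzoic acid; 5 2,3,4-trimethoxybenzoyl chloride
Product: 6 3,4,6-trimethoxy-2-[(2,3,4-trimethoxybenzoyl)oxy]benzoic acid
Conditions: 5 (1.0 equiv), Et3N (2.2 equiv), DMAP (0.1 equiv), CH2Cl2, 0 °C → rt; cold 0.5 M HCl wash
Reagents that add atoms: none
Why: DMAP-catalysed O-acylation of the only phenol: should the carboxylate react first, the mixed anhydride can pass on only its ring B acyl group, because the ring A carbonyl is shielded by two ortho substituents, and the neighbouring phenoxide takes it up through a six-membered transition state, the direction that O-acylsalicylates favour.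

Step 4
Reactants: 6 3,4,6-trimethoxy-2-[(2,3,4-trimethoxybenzoyl)oxy]benzoic acid
Product: 7 2-(chlorocarbonyl)-3,5,6-trimethoxyphenyl 2,3,4-trimethoxybenzoate
Conditions: (COCl)2 (1.5 equiv), DMF (cat.), CH2Cl2, 0 °C → rt; evaporate, strip with PhMe, use crude
Reagents that add atoms: oxalyl chloride, O=C(Cl)C(=O)Cl
Why: Acid chloride formation through the catalytic chloroiminium (Vilsmeier-type) salt runs without strong acid or heat, spares the aryl ester and the methyl ethers, and leaves only gases beside 7, so the moisture-sensitive product needs no purification.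

Step 5
Reactants: 7 2-(chlorocarbonyl)-3,5,6-trimethoxyphenyl 2,3,4-trimethoxybenzoate; 8 (methoxymethyl)triphenylphosphonium chloride
Product: 11 3,5,7,8,2',3',4'-heptamethoxyflavone, via ylide 9 (not isolated), via keto ylide 10 (not isolated)
Conditions: 8 (2.1 equiv), NaHMDS (2.0 equiv), THF, 0 °C; add 7 in THF, −78 °C → rt; filter under Ar, swap THF for PhMe, 110 °C
Reagents that add atoms: none
Why: Proposed new method: the non-stabilised ylide 9 is C-acylated by the acid chloride of 7 at −78 °C and a second equivalent of 9 removes the now acidic proton at once, which gives the α-methoxy-β-keto ylide 10 and returns one equivalent of salt 8. On heating, the ylide carbon of 10 adds to the adjacent aryl ester carbonyl in a 6-exo-trig closure (ring C: C3, C4, C4a, C8a, O1, C2), and the oxaphosphetane collapses with loss of triphenylphosphine oxide to leave C2=C3. The closest known reaction types are ylide acylation with transylidation and the intramolecular Wittig ester olefination of acylphosphoranes made from O-acylsalicylic acids, which gives 3-unsubstituted chromones and flavones; the new element is the fully substituted, methoxy-bearing ylide carbon. No stereocentre is formed, and the ring fixes the geometry of the new double bond. The step needs 9 to take the acid chloride before the aryl ester, which is secured by the gap in leaving-group ability, the low temperature, the exact 2:1 stoichiometry with base in slight deficit and the shielding of the ester by the 2'-OMe on one side and a 2,6-disubstituted aryloxy group on the other; afterwards only this ester is within reach of the ylide carbon. Lone-pair repulsion from the methoxy group should raise the nucleophilicity of 10 above that of ordinary keto ylides and so offset the added steric load.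

Step 6
Reactants: 11 3,5,7,8,2',3',4'-heptamethoxyflavone
Product: 13 5,8-dihydroxy-3,7,2',3',4'-pentamethoxyflavone, via quinone 12 (not isolated)
Conditions: CAN (2.5 equiv), MeCN–H2O 3:1, 0 °C; extract (EtOAc); sat. aq. Na2S2O4, rt, N2
Reagents that add atoms: water, O
Why: Oxidative demethylation of a 1,4-dimethoxyarene by cerium(IV) followed by quinone reduction: only the C5 and C8 methoxy groups are para to each other, ring A with its 1,2,4-trimethoxy array is the easiest ring to oxidise while ring B has no para pair, the change of 3,5,7,8-tetramethoxyflavones with methoxylated B rings into 7-methoxy-5,8-quinones is established flavone chemistry, and dithionite then adds two hydrogens to 12 in the neutral two-phase work-up without touching chromone or ethers.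

Compound list
1 | 1,2,3,5-tetramethoxybenzene | COc1cc(OC)c(OC)c(OC)c1 | starting material
2 | (2,3,4,6-tetramethoxyphenyl)lithium | [Li]c1c(OC)cc(OC)c(OC)c1OC | intermediate
3 | 2,3,4,6-tetramethoxybenzoic acid | COc1cc(OC)c(C(=O)O)c(OC)c1OC | intermediate
4 | 2-hydroxy-3,4,6-trimethoxybenzoic acid | COc1cc(OC)c(C(=O)O)c(O)c1OC | intermediate
5 | 2,3,4-trimethoxybenzoyl chloride | COc1ccc(C(=O)Cl)c(OC)c1OC | starting material
6 | 3,4,6-trimethoxy-2-[(2,3,4-trimethoxybenzoyl)oxy]benzoic acid | COc1cc(OC)c(C(=O)O)c(OC(=O)c2ccc(OC)c(OC)c2OC)c1OC | intermediate
7 | 2-(chlorocarbonyl)-3,5,6-trimethoxyphenyl 2,3,4-trimethoxybenzoate | COc1cc(OC)c(C(=O)Cl)c(OC(=O)c2ccc(OC)c(OC)c2OC)c1OC | intermediate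
8 | (methoxymethyl)triphenylphosphonium chloride | COC[P+](c1ccccc1)(c1ccccc1)c1ccccc1.[Cl-] | starting material
9 | (methoxymethylidene)triphenylphosphorane | COC=P(c1ccccc1)(c1ccccc1)c1ccccc1 | intermediate
10 | 3,5,6-trimethoxy-2-[methoxy(triphenyl-λ5-phosphanylidene)acetyl]phenyl 2,3,4-trimethoxybenzoate (keto ylide) | COc1cc(OC)c(C(=O)C(OC)=P(c2ccccc2)(c2ccccc2)c2ccccc2)c(OC(=O)c2ccc(OC)c(OC)c2OC)c1OC | intermediate
11 | 3,5,7,8,2',3',4'-heptamethoxyflavone | COc1ccc(-c2oc3c(OC)c(OC)cc(OC)c3c(=O)c2OC)c(OC)c1OC | intermediate
12 | 3,7-dimethoxy-2-(2,3,4-trimethoxyphenyl)-4H-chromene-4,5,8-trione (flavone-5,8-quinone) | COC1=CC(=O)C2=C(OC(c3ccc(OC)c(OC)c3OC)=C(OC)C2=O)C1=O | intermediate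
13 | 5,8-dihydroxy-3,7,2',3',4'-pentamethoxyflavone | COc1ccc(-c2oc3c(O)c(OC)cc(O)c3c(=O)c2OC)c(OC)c1OC | target

Total step count: 6
Longest linear sequence: 6 steps (1 → 3 → 4 → 6 → 7 → 11 → 13); 5 and 8 are bought.

Steps most likely to fail

Step 5 (Proposed new method).
- **What may go wrong:** Ring closure may be slow or fail, because a fully substituted ylide carbon must reach an ester carbonyl that is shielded on both sides. The basic ylide may also strip the aroyl group from O1, and the keto ylide may be protonated or hydrolysed before it cyclises.
- **Fallback:** It sets out from 7 and comes back at 11, and it uses known chemistry only.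
  - 7 is added at −78 °C to two equivalents of methylenetriphenylphosphorane (methyltriphenylphosphonium bromide, NaHMDS, THF). This gives the unsubstituted keto ylide 3,5,6-trimethoxy-2-[(triphenyl-λ5-phosphanylidene)acetyl]phenyl 2,3,4-trimethoxybenzoate F1.
  - Heating in toluene closes it by the established intramolecular ester olefination to 5,7,8,2',3',4'-hexamethoxyflavone F2.
  - C3 is then oxygenated with dimethyldioxirane (acetone–CH2Cl2, 0 °C, then a trace of TsOH) to 3-hydroxy-5,7,8,2',3',4'-hexamethoxyflavone F3.
  - O-methylation (MeI, K2CO3, acetone) gives 11.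

Step 6.
- **What may go wrong:** Ring B may be over-oxidised or nitrated by the cerium(IV) nitrate medium. The vinylogous-ester C7 methoxy group of the quinone may be lost by hydrolysis. The hydroquinone may be re-oxidised by air during isolation.
- **Fallback:** It sets out from 11 and comes back at 12.
  - The peri C5 methyl ether alone is cleaved through chelation to C4=O (AlCl3, MeCN, warm), which gives 5-hydroxy-3,7,8,2',3',4'-hexamethoxyflavone F4.
  - This para-methoxyphenol is oxidised under metal-free, nitrate-free conditions with PhI(OCOCF3)2 in MeCN–H2O at 0 °C to 12.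
  - 12 is reduced with dithionite as in step 6.

Step 2.
- **What may go wrong:** Site selectivity between the two ortho methoxy groups may be poor. Both may be cleaved, or the electron-rich acid may undergo protodecarboxylation, and acidic isomers are hard to separate. The site of cleavage can be checked by NOE, since H5 of 4 has two methoxy neighbours and the wrong isomer has only one.
- **Fallback:** It sets out from 1 and comes back at 6, so 4 and the acylation of a free acid are bypassed.
  - Vilsmeier–Haack formylation of 1 (POCl3, DMF) gives 2,3,4,6-tetramethoxybenzaldehyde F5.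
  - Magnesium iodide etherate (PhMe–Et2O, warm) is a reagent class with precedent for cleaving the more hindered ortho ether of 3-substituted 2,6-dimethoxybenzaldehydes. It gives 2-hydroxy-3,4,6-trimethoxybenzaldehyde F6.
  - The neutral salicylaldehyde isomers can be separated by chromatography, and mis-cleaved material can be re-methylated to F5.
  - Acylation with 5 (Et3N, DMAP, CH2Cl2) gives 2-formyl-3,5,6-trimethoxyphenyl 2,3,4-trimethoxybenzoate F7.
  - Pinnick oxidation (NaClO2, NaH2PO4, 2-methyl-2-butene, t-BuOH–H2O) gives 6.

Further compounds
F1 | step 5 | 3,5,6-trimethoxy-2-[(triphenyl-λ5-phosphanylidene)acetyl]phenyl 2,3,4-trimethoxybenzoate | COc1cc(OC)c(C(=O)C=P(c2ccccc2)(c2ccccc2)c2ccccc2)c(OC(=O)c2ccc(OC)c(OC)c2OC)c1OC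
F2 | step 5 | 5,7,8,2',3',4'-hexamethoxyflavone | COc1ccc(-c2cc(=O)c3c(OC)cc(OC)c(OC)c3o2)c(OC)c1OC
F3 | step 5 | 3-hydroxy-5,7,8,2',3',4'-hexamethoxyflavone | COc1ccc(-c2oc3c(OC)c(OC)cc(OC)c3c(=O)c2O)c(OC)c1OC
F4 | step 6 | 5-hydroxy-3,7,8,2',3',4'-hexamethoxyflavone | COc1ccc(-c2oc3c(OC)c(OC)cc(O)c3c(=O)c2OC)c(OC)c1OC
F5 | step 2 | 2,3,4,6-tetramethoxybenzaldehyde | COc1cc(OC)c(C=O)c(OC)c1OC
F6 | step 2 | 2-hydroxy-3,4,6-trimethoxybenzaldehyde | COc1cc(OC)c(C=O)c(O)c1OC
F7 | step 2 | 2-formyl-3,5,6-trimethoxyphenyl 2,3,4-trimethoxybenzoate | COc1cc(OC)c(C=O)c(OC(=O)c2ccc(OC)c(OC)c2OC)c1OC
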